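**Retrosynthetic overview**

- The target comes from a protected Z-macrolactone by removing two MOM ethers and one dimethyl acetal in the last step.
- The 12-membered ring comes from a 13-membered cyclic boronate complex by ring contraction: the ring B aryl carbon shifts 1,2 from boron to the alkenyl carbon, and anti-elimination turns the E-alkenylboronate into the Z-alkene.
- The open precursor is an ester of a diaryl ether acid (with an aryl bromide) and a (3S,4S)-alkenylboronate alcohol, made by Brown (Z)-γ-alkoxyallylboration of hexanal and cross-metathesis.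
- The diaryl ether comes from Cu-catalysed coupling of the ring A phenol (2-methylfuran + ethyl propiolate benzannulation) with a ring B iodide (3-bromophenol: iodination, MOM, ortho-lithiation/formylation, acetal).
- Ring order: ring A is built first, ring B is bought as 3-bromophenol, the macrocycle is closed last.

Assumption: 3-(methoxymethoxy)prop-1-ene (14) and (+)-Ipc2BOMe are catalogue chemicals, and the target is delivered as the open hydroxy-aldehyde drawn, although it may equilibrate with its seven-membered lactol.

**Route**

Step 1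
Reactants: 1 2-methylfuran; 2 ethyl propiolate
Product: 4 ethyl 5-hydroxy-2-methylbenzoate, via oxanorbornadiene adduct 3 (not isolated)
Conditions: AlCl3 (1.0 equiv), CH2Cl2, 0 °C to rt
Reagents that add atoms: none
Why: Lewis-acid-promoted Diels–Alder reaction of the furan with the activated propiolate (ester next to the methyl-bearing bridgehead), then opening of the oxygen bridge at that tertiary carbon and hydride shift/tautomerisation to the phenol, a furan benzannulation reported for this pair of reactants.

Step 2
Reactants: 5 3-bromophenol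
Product: 6 3-bromo-4-iodophenol
Conditions: N-iodosuccinimide, p-TsOH (10 mol%), MeCN, 0 °C to rt
Reagents that add atoms: N-iodosuccinimide, O=C1CCC(=O)N1I
Why: Electrophilic aromatic iodination in which the free phenol directs para under NIS/TsOH; the minor ortho isomer is removed by crystallisation.

Step 3
Reactants: 6 3-bromo-4-iodophenol
Product: 7 2-bromo-1-iodo-4-(methoxymethoxy)benzene
Conditions: MOMCl, i-Pr2NEt, CH2Cl2, 0 °C to rt
Reagents that add atoms: chloromethyl methyl ether, COCCl
Why: Standard MOM protection of the phenol (O-alkylation), which also installs the ortho-directing group for step 4.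

Step 4
Reactants: 7 2-bromo-1-iodo-4-(methoxymethoxy)benzene
Product: 9 2-bromo-3-iodo-6-(methoxymethoxy)benzaldehyde, via aryllithium 8 (not isolated)
Conditions: LiN(i-Pr)2, THF, −78 °C; DMF; AcOH quench
Reagents that add atoms: N,N-dimethylformamide, CN(C)C=O
Why: Directed ortho-metalation at the proton flanked by OMOM and Br (the most acidic site; the amide base deprotonates without halogen–lithium exchange), followed by formylation of the aryllithium with DMF.

Step 5
Reactants: 9 2-bromo-3-iodo-6-(methoxymethoxy)benzaldehyde
Product: 10 3-bromo-2-(dimethoxymethyl)-4-iodo-1-(methoxymethoxy)benzene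
Conditions: HC(OMe)3, MeOH, PPTS (2 mol%), rt; Et3N quench
Reagents that add atoms: trimethyl orthoformate, COC(OC)OC
Why: Acid-catalysed acetalisation driven by the orthoformate, which masks the aldehyde against the organolithium chemistry of step 11 while the aryl MOM ether survives the weak acid.

Step 6
Reactants: 4 ethyl 5-hydroxy-2-methylbenzoate; 10 3-bromo-2-(dimethoxymethyl)-4-iodo-1-(methoxymethoxy)benzene
Product: 11 ethyl 5-[2-bromo-3-(dimethoxymethyl)-4-(methoxymethoxy)phenoxy]-2-methylbenzoate
Conditions: CuI (10 mol%), N,N-dimethylglycine hydrochloride (30 mol%), Cs2CO3, 1,4-dioxane, 90 °C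
Reagents that add atoms: none
Why: Ullmann-type Cu-catalysed diaryl ether coupling, in which the C–I bond reacts well below the temperature needed for the doubly flanked C–Br bond.

Step 7
Reactants: 11 ethyl 5-[2-bromo-3-(dimethoxymethyl)-4-(methoxymethoxy)phenoxy]-2-methylbenzoate
Product: 12 5-[2-bromo-3-(dimethoxymethyl)-4-(methoxymethoxy)phenoxy]-2-methylbenzoic acid
Conditions: LiOH, THF/MeOH/H2O, 50 °C; then 1 M HCl to pH 4, 0 °C
Reagents that add atoms: lithium hydroxide, [Li+].[OH-]
Why: Saponification of the ethyl ester; acetal, MOM ether and aryl bromide are stable to base, and the acidification is kept cold and mild.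

Step 8
Reactants: 13 hexanal; 14 3-(methoxymethoxy)prop-1-ene
Product: 17 (3S,4S)-3-(methoxymethoxy)non-1-en-4-ol, via allylborane 15 (not isolated), via borinate 16 (not isolated)
Conditions: s-BuLi, THF, −78 °C; (+)-Ipc2BOMe; BF3·OEt2; then 13, −78 °C; NaOH, H2O2, 0 °C to rt
Reagents that add atoms: none
Why: Brown (Z)-γ-alkoxyallylboration, in which the chair transition state of the Z-allylborane gives the syn (threo) diol monoether and the isopinocampheyl groups from (−)-α-pinene set both new centres as 3S,4S, with the two oxygens already differentiated.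

Step 9
Reactants: 17 (3S,4S)-3-(methoxymethoxy)non-1-en-4-ol
Product: 18 (1E,3S,4S)-3-(methoxymethoxy)-1-(4,4,5,5-tetramethyl-1,3,2-dioxaborolan-2-yl)non-1-en-4-ol
Conditions: vinylboronic acid pinacol ester (3 equiv), RuCl2(H2IMes)(=CH-C6H4-2-O-i-Pr) (second-generation Hoveyda–Grubbs catalyst, 5 mol%), CH2Cl2, 40 °C
Reagents that add atoms: vinylboronic acid pinacol ester, C=CB1OC(C)(C)C(C)(C)O1
Why: Olefin cross-metathesis, which is E-selective with vinyl pinacol boronate and tolerates the allylic MOM ether and the free hydroxyl; the stereocentres are not touched.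

Step 10
Reactants: 12 5-[2-bromo-3-(dimethoxymethyl)-4-(methoxymethoxy)phenoxy]-2-methylbenzoic acid; 18 (1E,3S,4S)-3-(methoxymethoxy)-1-(4,4,5,5-tetramethyl-1,3,2-dioxaborolan-2-yl)non-1-en-4-ol
Product: 20 (1E,3S,4S)-3-(methoxymethoxy)-1-(4,4,5,5-tetramethyl-1,3,2-dioxaborolan-2-yl)non-1-en-4-yl 5-[2-bromo-3-(dimethoxymethyl)-4-(methoxymethoxy)phenoxy]-2-methylbenzoate, via mixed anhydride 19 (not isolated)
Conditions: 2,4,6-trichlorobenzoyl chloride, Et3N, toluene, rt; then 18, DMAP, toluene, rt to 40 °C
Reagents that add atoms: none
Why: Yamaguchi esterification through the mixed anhydride, which acylates the only free hydroxyl (C4) with retention because the C3 oxygen is blocked as its MOM ether.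

Step 11
Reactants: 20 (1E,3S,4S)-3-(methoxymethoxy)-1-(4,4,5,5-tetramethyl-1,3,2-dioxaborolan-2-yl)non-1-en-4-yl 5-[2-bromo-3-(dimethoxymethyl)-4-(methoxymethoxy)phenoxy]-2-methylbenzoate
Product: 24 Z-configured protected macrolactone (bis-MOM ether dimethyl acetal of the target), via aryllithium 21 (not isolated), via cyclic boronate complex 22 (not isolated), via iodoboronate 23 (not isolated)
Conditions: t-BuLi (2.05 equiv), THF, −100 °C, 2 mM; −78 °C, 30 min; I2 (1.2 equiv), THF, −78 °C; NaOMe/MeOH, −78 to 0 °C
Reagents that add atoms: none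
Why: Proposed new method: a macrocyclic, ring-contracting Zweifel olefination in which Br/Li exchange at −100 °C outruns attack on the hindered ester (Parham-type selectivity), the aryllithium 21 is captured intramolecularly by the alkenyl boronic ester to give the 13-membered cyclic boronate complex 22, iodine activates the alkene and triggers the polar 1,2-shift of the aryl carbon from boron to the alkenyl carbon anti to the new C–I bond (contracting the ring to the 12-membered iodoboronate 23), and methoxide-induced anti-elimination of boron and iodide converts the E-alkenylboronate stereospecifically into the Z-alkene; the closest known reaction is the intermolecular Zweifel olefination of aryllithiums with E-alkenyl pinacol boronates (I2, NaOMe, E to Z), and what is new is forming the boronate complex intramolecularly and using the 1,2-metallate shift to close a macrocycle.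

Step 12
Reactants: 24 Z-configured protected macrolactone (bis-MOM ether dimethyl acetal of the target)
Product: 25 CNP0238900.1 (target)
Conditions: Me2BBr (5 equiv), CH2Cl2, −78 °C; then THF/sat. aq NaHCO3, 0 °C
Reagents that add atoms: water, O
Why: Lewis-acid acetal cleavage (Guindon conditions), in which bromide opens the boron-activated O–CH2–O and ArCH(OMe)2 groups at −78 °C and aqueous work-up releases phenol, aldehyde and allylic alcohol without touching the hindered lactone, the Z-alkene or the two carbinol centres.

**Compound list**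

1 | 2-methylfuran | Cc1ccco1 | starting material
2 | ethyl propiolate | CCOC(=O)C#C | starting material
3 | oxanorbornadiene adduct (not isolated, racemic): ethyl 1-methyl-7-oxabicyclo[2.2.1]hepta-2,5-diene-2-carboxylate | CCOC(=O)C1=CC2C=CC1(C)O2 | intermediate
4 | ethyl 5-hydroxy-2-methylbenzoate | CCOC(=O)c1cc(O)ccc1C | intermediate
5 | 3-bromophenol | Oc1cccc(Br)c1 | starting material
6 | 3-bromo-4-iodophenol | Oc1ccc(I)c(Br)c1 | intermediate
7 | 2-bromo-1-iodo-4-(methoxymethoxy)benzene | COCOc1ccc(I)c(Br)c1 | intermediate
8 | aryllithium (not isolated): [2-bromo-3-iodo-6-(methoxymethoxy)phenyl]lithium | [Li]c1c(Br)c(I)ccc1OCOC | intermediate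
9 | 2-bromo-3-iodo-6-(methoxymethoxy)benzaldehyde | O=Cc1c(Br)c(I)ccc1OCOC | intermediate
10 | 3-bromo-2-(dimethoxymethyl)-4-iodo-1-(methoxymethoxy)benzene | COC(OC)c1c(Br)c(I)ccc1OCOC | intermediate
11 | ethyl 5-[2-bromo-3-(dimethoxymethyl)-4-(methoxymethoxy)phenoxy]-2-methylbenzoate | CCOC(=O)c1cc(Oc2ccc(OCOC)c(C(OC)OC)c2Br)ccc1C | intermediate
12 | 5-[2-bromo-3-(dimethoxymethyl)-4-(methoxymethoxy)phenoxy]-2-methylbenzoic acid | Cc1ccc(Oc2ccc(OCOC)c(C(OC)OC)c2Br)cc1C(=O)O | intermediate
13 | hexanal | CCCCCC=O | starting material
14 | 3-(methoxymethoxy)prop-1-ene (allyl methoxymethyl ether) | C=CCOCOC | starting material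
15 | allylborane (not isolated): [(Z)-3-(methoxymethoxy)prop-2-en-1-yl]diisopinocampheylborane, Ipc groups from (−)-α-pinene | COCO/C=C\CB([C@H]1C[C@H]2C[C@@H]([C@@H]1C)C2(C)C)[C@H]1C[C@H]2C[C@@H]([C@@H]1C)C2(C)C | intermediate
16 | borinate (not isolated): (3S,4S)-3-(methoxymethoxy)non-1-en-4-yl diisopinocampheylborinate | CCCCC[C@H](OB([C@H]1C[C@H]2C[C@@H]([C@@H]1C)C2(C)C)[C@H]1C[C@H]2C[C@@H]([C@@H]1C)C2(C)C)[C@@H](OCOC)C=C | intermediate
17 | (3S,4S)-3-(methoxymethoxy)non-1-en-4-ol | CCCCC[C@H](O)[C@@H](OCOC)C=C | intermediate
18 | (1E,3S,4S)-3-(methoxymethoxy)-1-(4,4,5,5-tetramethyl-1,3,2-dioxaborolan-2-yl)non-1-en-4-ol | CCCCC[C@H](O)[C@@H](OCOC)/C=C/B1OC(C)(C)C(C)(C)O1 | intermediate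
19 | mixed anhydride (not isolated) of acid 12 with 2,4,6-trichlorobenzoic acid | Cc1ccc(Oc2ccc(OCOC)c(C(OC)OC)c2Br)cc1C(=O)OC(=O)c1c(Cl)cc(Cl)cc1Cl | intermediate
20 | (1E,3S,4S)-3-(methoxymethoxy)-1-(4,4,5,5-tetramethyl-1,3,2-dioxaborolan-2-yl)non-1-en-4-yl 5-[2-bromo-3-(dimethoxymethyl)-4-(methoxymethoxy)phenoxy]-2-methylbenzoate | CCCCC[C@H](OC(=O)c1cc(Oc2ccc(OCOC)c(C(OC)OC)c2Br)ccc1C)[C@@H](OCOC)/C=C/B1OC(C)(C)C(C)(C)O1 | intermediate
21 | aryllithium (not isolated): 20 with Li in place of Br | CCCCC[C@H](OC(=O)c1cc(Oc2ccc(OCOC)c(C(OC)OC)c2[Li])ccc1C)[C@@H](OCOC)/C=C/B1OC(C)(C)C(C)(C)O1 | intermediate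
22 | cyclic boronate complex (not isolated): lithium salt of the 13-membered ring in which boron carries the ring B carbon, the E-alkenyl carbon and pinacol | [Li+].CCCCC[C@@H]1OC(=O)c2cc(ccc2C)Oc2ccc(OCOC)c(C(OC)OC)c2[B-]3(OC(C)(C)C(C)(C)O3)/C=C/[C@@H]1OCOC | intermediate
23 | iodoboronate (not isolated): 12-membered ring with aryl and boryl on one carbon and iodine on the next, aryl and iodine added anti; one of two possible anti diastereomers shown, both give the same alkene | CCCCC[C@@H]1OC(=O)c2cc(ccc2C)Oc2ccc(OCOC)c(C(OC)OC)c2[C@H](B3OC(C)(C)C(C)(C)O3)[C@@H](I)[C@@H]1OCOC | intermediate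
24 | Z-configured protected macrolactone: the target with the phenol and the allylic alcohol as MOM ethers and the aldehyde as dimethyl acetal; both carbinol carbons S | CCCCC[C@@H]1OC(=O)c2cc(ccc2C)Oc2ccc(OCOC)c(C(OC)OC)c2/C=C\[C@@H]1OCOC | intermediate
25 | CNP0238900.1: 12-membered (Z)-macrolactone, S at the pentyl-bearing ester carbon, S at the allylic carbinol | CCCCC[C@@H]1OC(=O)c2cc(ccc2C)Oc2ccc(O)c(C=O)c2/C=C\[C@@H]1O | target

**Step count and risk**

Total: 12 steps. Longest linear sequence: 9 steps (5 → 25 through steps 2, 3, 4, 5, 6, 7, 10, 11, 12).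

Most likely to fail, first: step 11, the proposed new ring contraction. The ways it can go wrong are t-BuLi adding to boron before the exchange, intermolecular boronate formation giving oligomers, ipso-iodination of the aryl–boron bond, and methoxide opening the new lactone. The fallback uses known chemistry, sets out from 20 and comes back at 24. Intramolecular Suzuki–Miyaura coupling of the same aryl bromide and alkenyl boronate (Pd(OAc)2, SPhos, K3PO4, THF/H2O, 60 °C, 1 mM) closes the ring with retention and gives the E-configured protected macrolactone F1. Triplet-sensitised E-to-Z isomerisation (Ir(ppy)3, 450 nm LEDs, MeCN, rt), in which the twisted Z-styrene is no longer excited, then gives 24.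

Second: step 6, the diaryl ether coupling. The iodide sits next to a bromide, and the acetal and MOM groups limit how far the conditions can be pushed. The fallback sets out from 10 and comes back at 11, with the polarity of the ring B partner reversed. Iodine–magnesium exchange (i-PrMgCl·LiCl, THF, −40 °C, selective for C–I), B(OMe)3 and aqueous work-up give [2-bromo-3-(dimethoxymethyl)-4-(methoxymethoxy)phenyl]boronic acid F2. Chan–Lam coupling of this acid with phenol 4 (Cu(OAc)2, pyridine, 4 Å MS, air, CH2Cl2, rt) gives 11.

Third: step 4, the ortho-lithiation of an arene that carries both bromine and iodine. Halogen migration or aryne formation can compete. The fallback sets out from 5 and comes back at 9, with the order of events changed so that the lithiation is done before any iodine is present. MOM protection of 5 (MOMCl, i-Pr2NEt) gives 1-bromo-3-(methoxymethoxy)benzene F3. Lithiation between OMOM and Br (LiN(i-Pr)2, THF, −78 °C) and DMF give 2-bromo-6-(methoxymethoxy)benzaldehyde F4. Iodination para to the MOM ether (N-iodosuccinimide, TFA 5 mol%, MeCN, rt) gives 9.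

**Further compounds**

F1 | step 11 | E-configured protected macrolactone (E isomer of 24) | CCCCC[C@@H]1OC(=O)c2cc(ccc2C)Oc2ccc(OCOC)c(C(OC)OC)c2/C=C/[C@@H]1OCOC
F2 | step 6 | [2-bromo-3-(dimethoxymethyl)-4-(methoxymethoxy)phenyl]boronic acid | COCOc1ccc(B(O)O)c(Br)c1C(OC)OC
F3 | step 4 | 1-bromo-3-(methoxymethoxy)benzene | COCOc1cccc(Br)c1
F4 | step 4 | 2-bromo-6-(methoxymethoxy)benzaldehyde | COCOc1cccc(Br)c1C=O
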